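**Assumption:** the SMILES is read as (3R)-licoricidin, and the Evans oxazolidinone is treated as a recoverable reagent (none of its atoms reach the target).

## Retrosynthetic overview

1. Licoricidin ⇐ MOM removal; the C7–OH ⇐ C7–Br (Pd hydroxylation), so a 3,5-dibromophenol-derived A-ring supplies both C8a–O and C7–O.
2. The pyran ring (the only ring built) ⇐ intramolecular Cu-catalysed C–O coupling of the C2 alcohol onto C8a–Br.
3. The C3 stereocentre and C3–C4 bond ⇐ Evans alkylation of a B-ring arylacetyl oxazolidinone (fragment B, 16) with an A-ring benzyl bromide (fragment A, 8).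
4. Fragment A ⇐ 1,3-dibromobenzene: C–H borylation/oxidation, then phenol-directed ortho-prenylation and ortho-formylation, with regiochemistry fixed by the symmetry of 3,5-dibromophenol.
5. Fragment B ⇐ resorcinol: bis-MOM ether, two directed ortho-lithiations (prenyl, then hydroxyethyl), oxidation, auxiliary attachment.

## Fragment A

**Step 1**
Reactants: 1, 1,3-dibromobenzene
Product: 2, 3,5-dibromophenol
Conditions: [Ir(cod)OMe]2 (1 mol %), dtbpy, B2pin2, THF, 80 °C; then Oxone, acetone/H2O, rt (one pot)
Reagents that add atoms: Oxone (KHSO5), [K+].[O-]S(=O)(=O)OO (phenol oxygen)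
Why: Sterically controlled Ir-catalysed C–H borylation (Hartwig–Miyaura/Maleczka–Smith) occurs only at C5, the one C–H not ortho to bromine, and the boronate is oxidised to the phenol with aryl bromides untouched.

**Step 2**
Reactants: 2, 3,5-dibromophenol; 3, prenyl bromide
Product: 4, 3,5-dibromo-2-(3-methylbut-2-en-1-yl)phenol
Conditions: NaH (1.0 equiv), toluene, 0 °C → rt; then 3, rt → 50 °C
Reagents that add atoms: prenyl bromide (3), CC(C)=CCBr
Why: Ortho C-alkylation of the tight sodium phenoxide ion pair in a non-polar solvent; the two ortho carbons are equivalent and the para carbon is buried between two bromines, so only one C-prenyl isomer can form (the O-prenyl ether by-product is separated).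

**Step 3**
Reactants: 4
Product: 5, 4,6-dibromo-2-hydroxy-3-(3-methylbut-2-en-1-yl)benzaldehyde
Conditions: MgCl2, Et3N, (CH2O)n, MeCN, reflux
Reagents that add atoms: paraformaldehyde, C=O
Why: Casnati–Skattebøl magnesium-mediated formylation is ortho-specific, and only one ortho position remains, so the aldehyde lands between the OH and a bromine.

**Step 4**
Reactants: 5
Product: 6, 4,6-dibromo-2-methoxy-3-(3-methylbut-2-en-1-yl)benzaldehyde
Conditions: MeI, K2CO3, DMF, 40 °C
Reagents that add atoms: iodomethane, CI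
Why: Williamson O-methylation of the acidic, chelated phenol fixes the methoxy group between the prenyl and the future C4 carbon.

**Step 5**
Reactants: 6
Product: 7, [4,6-dibromo-2-methoxy-3-(3-methylbut-2-en-1-yl)phenyl]methanol
Conditions: NaBH4, MeOH/THF, 0 °C
Reagents that add atoms: none
Why: Chemoselective borohydride reduction of the aldehyde; aryl bromides and the prenyl alkene are inert.

**Step 6**
Reactants: 7
Product: 8, 1,5-dibromo-2-(bromomethyl)-3-methoxy-4-(3-methylbut-2-en-1-yl)benzene (fragment A)
Conditions: CBr4, PPh3, CH2Cl2, 0 °C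
Reagents that add atoms: CBr4, BrC(Br)(Br)Br
Why: Appel bromination under neutral conditions avoids HBr addition to the prenyl group; the two ring bromines make this benzyl bromide stable enough to isolate.

## Fragment B

**Step 7**
Reactants: 9, resorcinol
Product: 10, 1,3-bis(methoxymethoxy)benzene
Conditions: MOMCl, i-Pr2NEt, CH2Cl2, 0 °C → rt
Reagents that add atoms: MOMCl, COCCl (two equivalents)
Why: Acetal protection of both phenols installs the directing groups needed for the two lithiations.

**Step 8**
Reactants: 10; 3, prenyl bromide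
Product: 11, 1,3-bis(methoxymethoxy)-2-(3-methylbut-2-en-1-yl)benzene
Conditions: n-BuLi, THF, 0 °C → rt; CuI (10 mol %), then 3, –78 °C → rt
Reagents that add atoms: prenyl bromide (3), CC(C)=CCBr
Why: Directed ortho-metalation takes place at C2, between the two OMOM groups, and copper-mediated SN2 alkylation gives the linear prenyl group.

**Step 9**
Reactants: 11; 12, ethylene oxide
Product: 13, 2-[2,4-bis(methoxymethoxy)-3-(3-methylbut-2-en-1-yl)phenyl]ethan-1-ol
Conditions: n-BuLi, THF, 0 °C; then 12, BF3·OEt2, –78 °C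
Reagents that add atoms: ethylene oxide (12), C1CO1
Why: A second directed ortho-metalation can only occur ortho to an OMOM group (C4 ≡ C6), and BF3-assisted epoxide opening by the aryllithium adds the two-carbon chain.

**Step 10**
Reactants: 13
Product: 14, 2-[2,4-bis(methoxymethoxy)-3-(3-methylbut-2-en-1-yl)phenyl]acetaldehyde
Conditions: Dess–Martin periodinane, NaHCO3, CH2Cl2, 0 °C → rt (used crude)
Reagents that add atoms: none
Why: Buffered Dess–Martin oxidation is neutral and leaves the MOM ethers and the alkene alone.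

**Step 11**
Reactants: 14
Product: 15, 2-[2,4-bis(methoxymethoxy)-3-(3-methylbut-2-en-1-yl)phenyl]acetic acid
Conditions: NaClO2, NaH2PO4, 2-methyl-2-butene (excess), t-BuOH/H2O, 0 °C
Reagents that add atoms: sodium chlorite, [Na+].[O-]Cl=O
Why: Pinnick oxidation; the large excess of scavenger protects the prenyl alkene and electron-rich ring from HOCl.

**Step 12**
Reactants: 15
Product: 16, (4R)-4-benzyl-3-{[2,4-bis(methoxymethoxy)-3-(3-methylbut-2-en-1-yl)phenyl]acetyl}-1,3-oxazolidin-2-one (fragment B)
Conditions: PivCl, Et3N, THF, –20 °C; then (R)-4-benzyl-2-oxazolidinone, LiCl, rt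
Reagents that add atoms: (R)-4-benzyl-2-oxazolidinone (chiral auxiliary, cleaved in step 14), O=C1N[C@H](Cc2ccccc2)CO1
Why: Mixed-anhydride N-acylation attaches the Evans auxiliary without touching the acetals.

## Coupling and endgame

**Step 13**
Reactants: 16 (fragment B); 8 (fragment A)
Product: 17, (4R)-4-benzyl-3-{(2R)-2-[2,4-bis(methoxymethoxy)-3-(3-methylbut-2-en-1-yl)phenyl]-3-[4,6-dibromo-2-methoxy-3-(3-methylbut-2-en-1-yl)phenyl]propanoyl}-1,3-oxazolidin-2-one
Conditions: NaHMDS (1.05 equiv), THF, –78 °C; then 8, –78 → –40 °C; AcOH quench at –78 °C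
Reagents that add atoms: none (both partners are numbered reactants)
Why: Evans asymmetric alkylation: the chelated Z-sodium enolate is attacked by the benzyl bromide on the face opposite the auxiliary benzyl group, and the (R)-auxiliary gives the (2R) centre, which becomes C3-(R) of the isoflavan.

**Step 14**
Reactants: 17
Product: 18, (2R)-2-[2,4-bis(methoxymethoxy)-3-(3-methylbut-2-en-1-yl)phenyl]-3-[4,6-dibromo-2-methoxy-3-(3-methylbut-2-en-1-yl)phenyl]propan-1-ol
Conditions: LiBH4, MeOH (1 equiv), Et2O/THF, 0 °C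
Reagents that add atoms: none
Why: Reductive cleavage of the imide gives the primary alcohol and releases the auxiliary without epimerising the α-aryl centre; the CIP descriptor is unchanged.

**Step 15**
Reactants: 18
Product: 19, (3R)-7-bromo-3-[2,4-bis(methoxymethoxy)-3-(3-methylbut-2-en-1-yl)phenyl]-5-methoxy-6-(3-methylbut-2-en-1-yl)-3,4-dihydro-2H-chromene
Conditions: CuI (10 mol %), 3,4,7,8-tetramethyl-1,10-phenanthroline (20 mol %), Cs2CO3, toluene, 110 °C
Reagents that add atoms: none
Why: Intramolecular Ullmann-type etherification: the copper alkoxide can only reach the bromine ortho to the tether, so the six-membered pyran closes and the remote C7–Br is retained; the stereocentre is not involved.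

**Step 16**
Reactants: 19
Product: 20, (3R)-3-[2,4-bis(methoxymethoxy)-3-(3-methylbut-2-en-1-yl)phenyl]-5-methoxy-6-(3-methylbut-2-en-1-yl)-3,4-dihydro-2H-chromen-7-ol
Conditions: Pd2(dba)3 (2 mol %), t-BuXPhos (8 mol %), KOH, 1,4-dioxane/H2O, 100 °C
Reagents that add atoms: potassium hydroxide, [K+].[OH-]
Why: Buchwald Pd-catalysed hydroxylation converts the remaining aryl bromide to the C7 phenol; MOM ethers and prenyl groups are stable to aqueous base.

**Step 17**
Reactants: 20
Product: 21, (3R)-licoricidin, 4-[(3R)-7-hydroxy-5-methoxy-6-(3-methylbut-2-en-1-yl)-3,4-dihydro-2H-chromen-3-yl]-2-(3-methylbut-2-en-1-yl)benzene-1,3-diol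
Conditions: 3 M aq HCl/MeOH (1:4), rt → 40 °C, stopped at full conversion
Reagents that add atoms: none
Why: Mild acidic acetal hydrolysis removes both MOM groups below the threshold for prenyl-phenol cyclisation and does not touch the C3 stereocentre.

## Compound list

1 | 1,3-dibromobenzene | Brc1cccc(Br)c1 | starting material
2 | 3,5-dibromophenol | Oc1cc(Br)cc(Br)c1 | intermediate
3 | prenyl bromide (1-bromo-3-methylbut-2-ene) | CC(C)=CCBr | starting material
4 | 3,5-dibromo-2-(3-methylbut-2-en-1-yl)phenol | CC(C)=CCc1c(O)cc(Br)cc1Br | intermediate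
5 | 4,6-dibromo-2-hydroxy-3-(3-methylbut-2-en-1-yl)benzaldehyde | CC(C)=CCc1c(O)c(C=O)c(Br)cc1Br | intermediate
6 | 4,6-dibromo-2-methoxy-3-(3-methylbut-2-en-1-yl)benzaldehyde | COc1c(CC=C(C)C)c(Br)cc(Br)c1C=O | intermediate
7 | [4,6-dibromo-2-methoxy-3-(3-methylbut-2-en-1-yl)phenyl]methanol | COc1c(CC=C(C)C)c(Br)cc(Br)c1CO | intermediate
8 | 1,5-dibromo-2-(bromomethyl)-3-methoxy-4-(3-methylbut-2-en-1-yl)benzene | COc1c(CC=C(C)C)c(Br)cc(Br)c1CBr | intermediate
9 | resorcinol | Oc1cccc(O)c1 | starting material
10 | 1,3-bis(methoxymethoxy)benzene | COCOc1cccc(OCOC)c1 | intermediate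
11 | 1,3-bis(methoxymethoxy)-2-(3-methylbut-2-en-1-yl)benzene | COCOc1cccc(OCOC)c1CC=C(C)C | intermediate
12 | ethylene oxide | C1CO1 | starting material
13 | 2-[2,4-bis(methoxymethoxy)-3-(3-methylbut-2-en-1-yl)phenyl]ethan-1-ol | COCOc1ccc(CCO)c(OCOC)c1CC=C(C)C | intermediate
14 | 2-[2,4-bis(methoxymethoxy)-3-(3-methylbut-2-en-1-yl)phenyl]acetaldehyde | COCOc1ccc(CC=O)c(OCOC)c1CC=C(C)C | intermediate
15 | 2-[2,4-bis(methoxymethoxy)-3-(3-methylbut-2-en-1-yl)phenyl]acetic acid | COCOc1ccc(CC(=O)O)c(OCOC)c1CC=C(C)C | intermediate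
16 | (4R)-4-benzyl-3-{[2,4-bis(methoxymethoxy)-3-prenylphenyl]acetyl}-1,3-oxazolidin-2-one | COCOc1ccc(CC(=O)N2[C@H](Cc3ccccc3)COC2=O)c(OCOC)c1CC=C(C)C | intermediate
17 | (4R)-4-benzyl-3-{(2R)-2-[2,4-bis(methoxymethoxy)-3-prenylphenyl]-3-[4,6-dibromo-2-methoxy-3-prenylphenyl]propanoyl}-1,3-oxazolidin-2-one | COCOc1ccc([C@@H](Cc2c(Br)cc(Br)c(CC=C(C)C)c2OC)C(=O)N2[C@H](Cc3ccccc3)COC2=O)c(OCOC)c1CC=C(C)C | intermediate
18 | (2R)-2-[2,4-bis(methoxymethoxy)-3-prenylphenyl]-3-[4,6-dibromo-2-methoxy-3-prenylphenyl]propan-1-ol | COCOc1ccc([C@@H](Cc2c(Br)cc(Br)c(CC=C(C)C)c2OC)CO)c(OCOC)c1CC=C(C)C | intermediate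
19 | (3R)-7-bromo-3-[2,4-bis(methoxymethoxy)-3-prenylphenyl]-5-methoxy-6-prenyl-3,4-dihydro-2H-chromene | COCOc1ccc([C@H]2Cc3c(OC)c(CC=C(C)C)c(Br)cc3OC2)c(OCOC)c1CC=C(C)C | intermediate
20 | (3R)-3-[2,4-bis(methoxymethoxy)-3-prenylphenyl]-5-methoxy-6-prenyl-3,4-dihydro-2H-chromen-7-ol | COCOc1ccc([C@H]2Cc3c(OC)c(CC=C(C)C)c(O)cc3OC2)c(OCOC)c1CC=C(C)C | intermediate
21 | (3R)-licoricidin | COc1c(CC=C(C)C)c(O)cc2c1C[C@H](c1ccc(O)c(CC=C(C)C)c1O)CO2 | target

(prenyl = 3-methylbut-2-en-1-yl)

## Totals and risks

Total step count: 17.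
Longest linear sequence: 11 steps (steps 1–6 then 13–17; the fragment B branch, steps 7–12 then 13–17, is the same length).

The three steps most likely to fail:

1. **Step 2, direct ortho C-prenylation of an electron-poor phenoxide** (O-alkylation and bis-alkylation compete). Fallback: switch to a sigmatropic route — O-alkylate 2 with 3-chloro-3-methylbut-1-yne (CuCl2, DBU), semi-hydrogenate (Lindlar), and run an aromatic Claisen rearrangement of the 1,1-dimethylallyl ether; symmetry still guarantees a single ortho-prenyl product.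
2. **Step 13, Evans alkylation** (2,6-disubstituted benzyl bromide; base-labile α-aryl centre). Fallback: condense aldehyde 6 with acid 15 (Perkin, Ac2O/Et3N) to the (E)-2,3-diarylacrylic acid, set C3 by carboxyl-directed asymmetric hydrogenation (Ir–SIPHOX or Ru–BINAP type, which should spare the non-coordinating prenyl alkenes), then reduce with LiAlH4 to 18.
3. **Step 17, acidic MOM removal next to prenyl groups** (risk of cyclisation to dimethylchromans). Fallback: build fragment B with SEM ethers instead of MOM (same directed lithiations) and unmask at the end with fluoride (TBAF), so no Brønsted acid meets the ortho-prenyl phenols.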